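The route builds ring A de novo instead of attaching the side chain to a preformed phloroglucinol. C8, flanked by the oxygenated carbons C7 and C8a, is read as the substituted carbon of an ynol ether, and the side chain as ring-opened (R)-limonene whose former ring carbon becomes C8. The key step, a thermal benzannulation of a limonene-derived siloxyalkyne with a 3-silyloxycyclobutenone, forms C8–C8a and C6–C7, closes ring A and delivers the 8-alkylphloroglucinol with the (R)-centre in place and only O8a unprotected. Ring C is then grown from that single free phenol and C2 is set by catalytic asymmetric aryl addition.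

Key step: step 7

Remark: commercial (+)-limonene 1,2-oxide is a cis/trans mixture at the epoxide; both isomers give the same keto aldehyde, so it is used as such. 3-Ethoxycyclobut-2-en-1-one is taken as a purchased starting material.

Step 1
Reactants: 1 (4R)-limonene 1,2-oxide
Product: 2 (3R)-6-oxo-3-(prop-1-en-2-yl)heptanal
Conditions: H5IO6 (1.2 equiv), THF/H2O 4:1, 0 °C to rt
Reagents that add atoms: water, O
Why: Acid-promoted epoxide hydrolysis followed in the same flask by Malaprade glycol cleavage should cut only the C1–C2 bond of the ring, leaving the isopropenyl group and the C4 stereocenter (the future side-chain centre) untouched.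

Step 2
Reactants: 2 (3R)-6-oxo-3-(prop-1-en-2-yl)heptanal
Product: 3 (5R)-8,8-dibromo-5-(prop-1-en-2-yl)oct-7-en-2-one
Conditions: CBr4 (2 equiv), PPh3 (4 equiv), CH2Cl2, 0 °C
Reagents that add atoms: carbon tetrabromide, BrC(Br)(Br)Br
Why: The dibromoolefination stage of the Corey–Fuchs reaction (Wittig reaction of Ph3P=CBr2) is fast for aldehydes and should leave the methyl ketone untouched at 0 °C.

Step 3
Reactants: 3 (5R)-8,8-dibromo-5-(prop-1-en-2-yl)oct-7-en-2-one
Product: 4 (5R)-8,8-dibromo-2-methyl-5-(prop-1-en-2-yl)oct-7-en-2-ol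
Conditions: MeMgBr (1.3 equiv), THF, −78 to 0 °C; aq. NH4Cl
Reagents that add atoms: methylmagnesium bromide, C[Mg]Br
Why: Grignard addition to the methyl ketone should give the tertiary carbinol, the 1,1-dibromoalkene being inert to MeMgBr below 0 °C.

Step 4
Reactants: 4 (5R)-8,8-dibromo-2-methyl-5-(prop-1-en-2-yl)oct-7-en-2-ol
Product: 5 triethylsilyl ether of 4
Conditions: TESOTf (1.3 equiv), 2,6-lutidine (2 equiv), CH2Cl2, −78 to 0 °C
Reagents that add atoms: triethylsilyl triflate, CC[Si](CC)(CC)OS(=O)(=O)C(F)(F)F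
Why: Silyl triflate/lutidine silylation should cap the hindered tertiary alcohol so that it cannot quench organolithiums or the ketene of the key step.

Step 5
Reactants: 5 triethylsilyl ether of 4
Product: 8 triisopropyl{[(4R)-7-methyl-4-(prop-1-en-2-yl)-7-(triethylsilyloxy)oct-1-yn-1-yl]oxy}silane, via lithium acetylide 6 (not isolated), via lithium ynolate 7 (not isolated)
Conditions: n-BuLi (2.1 equiv), THF, −78 °C; LiOOt-Bu (1.3 equiv, from t-BuOOH/LiHMDS), −78 to 0 °C; TIPSOTf (1.5 equiv), −78 °C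
Reagents that add atoms: lithium tert-butyl peroxide, CC(C)(C)OO[Li]; triisopropylsilyl triflate, CC(C)[Si](C(C)C)(C(C)C)OS(=O)(=O)C(F)(F)F
Why: The second stage of the Corey–Fuchs reaction should give the lithium acetylide, electrophilic oxygen transfer from the lithium peroxide should convert it into the ynolate, and the bulky silyl triflate should silylate on oxygen to an isolable siloxyalkyne, all remote from the stereocenter.

Step 6
Reactants: 9 3-ethoxycyclobut-2-en-1-one
Product: 11 3-(triisopropylsilyloxy)cyclobut-2-en-1-one, via cyclobutane-1,3-dione 10 (not isolated)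
Conditions: 2 M aq. HCl, 0 °C, then evaporation; TIPSOTf (1.1 equiv), Et3N (1.5 equiv), CH2Cl2, −78 to 0 °C
Reagents that add atoms: water, O; triisopropylsilyl triflate, CC(C)[Si](C(C)C)(C(C)C)OS(=O)(=O)C(F)(F)F
Why: Acid hydrolysis of the vinylogous ester followed by O-silylation of the enolizable 1,3-dione (silyl enol ether formation) should exchange the ethyl group for a fluoride-labile silyl group.

Step 7
Reactants: 8 triisopropyl{[(4R)-7-methyl-4-(prop-1-en-2-yl)-7-(triethylsilyloxy)oct-1-yn-1-yl]oxy}silane; 11 3-(triisopropylsilyloxy)cyclobut-2-en-1-one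
Product: 16 2-[(2R)-5-methyl-2-(prop-1-en-2-yl)-5-(triethylsilyloxy)hexyl]-3,5-bis(triisopropylsilyloxy)phenol, via vinylketene 12 (not isolated), via 4-vinylcyclobutenone 13 (not isolated), via dienylketene 14 (not isolated), via cyclohexadienone 15 (not isolated)
Conditions: PhMe (0.3 M), 80 °C, 11 (1.3 equiv) added by syringe pump, then 110 °C
Reagents that add atoms: none
Why: Heating should open cyclobutenone 11 by 4π-electrocyclic ring opening to the (2-silyloxyvinyl)ketene 12, to which the electron-rich siloxyalkyne 8 adds in a regiospecific [2+2] (its nucleophilic carbon β to oxygen, the one bearing the side-chain CH2, bonds to the ketene carbonyl carbon) to give 4-vinylcyclobutenone 13, which opens again (4π) to dienylketene 14, closes by 6π-electrocyclization to cyclohexadienone 15 and tautomerizes to phenol 16. The closest known reaction type is the Danheiser benzannulation of cyclobutenones with trialkylsilyloxyalkynes, which gives 2-substituted resorcinol monosilyl ethers. Ring A is the only ring closed, a six-membered carbocycle whose last bond C4a–C8a forms by thermal disrotatory 6π-electrocyclization after the [2+2] has made C8–C8a and C6–C7. No stereocenter is created (the sp3 carbon of 13 is erased on aromatization), and the (R) centre, two carbons from the alkyne and not enolizable, is carried through. The step needs regiocontrol in the [2+2], secured by the ynol ether polarization (it places C8 between the ketene-derived C8a–OH and the alkyne-derived C7–OSi and leaves the cyclobutenone oxygen at C5), and chemoselectivity for the siloxyalkyne over the isopropenyl group, secured by the much higher nucleophilicity of the ynol ether; slow addition of 11 should keep the ketene from acylating the product.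

Step 8
Reactants: 16 2-[(2R)-5-methyl-2-(prop-1-en-2-yl)-5-(triethylsilyloxy)hexyl]-3,5-bis(triisopropylsilyloxy)phenol
Product: 17 2-hydroxy-3-[(2R)-5-methyl-2-(prop-1-en-2-yl)-5-(triethylsilyloxy)hexyl]-4,6-bis(triisopropylsilyloxy)benzaldehyde
Conditions: MgCl2 (2 equiv), Et3N (4 equiv), (CH2O)n (6 equiv), MeCN, reflux
Reagents that add atoms: paraformaldehyde (as formaldehyde), C=O
Why: Magnesium-phenoxide-directed ortho-formylation (Casnati–Skattebøl) should deliver formaldehyde through a six-membered chelate to C4a, the only free ortho position, and oxidize the benzylic alkoxide by hydride transfer to a second formaldehyde.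

Step 9
Reactants: 17 2-hydroxy-3-[(2R)-5-methyl-2-(prop-1-en-2-yl)-5-(triethylsilyloxy)hexyl]-4,6-bis(triisopropylsilyloxy)benzaldehyde
Product: 18 1-{2-hydroxy-3-[(2R)-5-methyl-2-(prop-1-en-2-yl)-5-(triethylsilyloxy)hexyl]-4,6-bis(triisopropylsilyloxy)phenyl}prop-2-yn-1-ol (carbinol epimers)
Conditions: HC≡CMgBr (3 equiv), THF, −40 to 0 °C; aq. NH4Cl
Reagents that add atoms: ethynylmagnesium bromide, C#C[Mg]Br
Why: Grignard addition of the acetylide to the aldehyde (one equivalent is spent on the phenol) should give the propargylic alcohol, whose new carbinol centre is removed in the next step.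

Step 10
Reactants: 18 1-{2-hydroxy-3-[(2R)-5-methyl-2-(prop-1-en-2-yl)-5-(triethylsilyloxy)hexyl]-4,6-bis(triisopropylsilyloxy)phenyl}prop-2-yn-1-ol
Product: 21 8-[(2R)-5-methyl-2-(prop-1-en-2-yl)-5-(triethylsilyloxy)hexyl]-5,7-bis(triisopropylsilyloxy)-4H-chromen-4-one, via ynone 19 (not isolated), via enaminone 20 (not isolated)
Conditions: MnO2 (15 equiv), CH2Cl2, rt; filter; Et2NH (1.5 equiv), EtOH, rt; AcOH (2 equiv), 40 °C
Reagents that add atoms: none
Why: MnO2 oxidation of the benzylic propargylic alcohol should give the ynone, aza-Michael addition of diethylamine the enaminone, and addition–elimination by the ortho phenol the pyranone (the enaminone route to chromones), which guarantees the 6-endo outcome.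

Step 11
Reactants: 22 4-bromobenzene-1,3-diol
Product: 23 1-bromo-2,4-bis(tert-butyldimethylsilyloxy)benzene
Conditions: TBSCl (2.4 equiv), imidazole (5 equiv), DMF, rt
Reagents that add atoms: tert-butyldimethylsilyl chloride, CC(C)(C)[Si](C)(C)Cl
Why: Imidazole-promoted silylation of both phenols is routine and gives fluoride-labile protection matching ring A.

Step 12
Reactants: 23 1-bromo-2,4-bis(tert-butyldimethylsilyloxy)benzene
Product: 24 [2,4-bis(tert-butyldimethylsilyloxy)phenyl]boronic acid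
Conditions: B(Oi-Pr)3 (1.5 equiv) premixed, n-BuLi (1.2 equiv), THF/PhMe, −78 °C; aq. NH4Cl
Reagents that add atoms: triisopropyl borate, CC(C)OB(OC(C)C)OC(C)C; water, O
Why: Bromine–lithium exchange with in situ borate trapping should capture the aryllithium before the ortho silyl group can migrate from O to C (retro-Brook), and hydrolysis of the borate gives the boronic acid.

Step 13
Reactants: 21 8-[(2R)-5-methyl-2-(prop-1-en-2-yl)-5-(triethylsilyloxy)hexyl]-5,7-bis(triisopropylsilyloxy)-4H-chromen-4-one; 24 [2,4-bis(tert-butyldimethylsilyloxy)phenyl]boronic acid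
Product: 25 (2S)-2-[2,4-bis(tert-butyldimethylsilyloxy)phenyl]-8-[(2R)-5-methyl-2-(prop-1-en-2-yl)-5-(triethylsilyloxy)hexyl]-5,7-bis(triisopropylsilyloxy)chroman-4-one
Conditions: [RhCl(C2H4)2]2 (2.5 mol %), chiral 2,5-diphenylbicyclo[2.2.2]octa-2,5-diene ligand (5.5 mol %), 24 (2.5 equiv), aq. K3PO4 (0.5 equiv), PhMe/H2O 10:1, 40 °C
Reagents that add atoms: none
Why: Rhodium(I)/chiral-diene-catalysed asymmetric 1,4-addition (Hayashi–Miyaura) should insert the chromone C2=C3 bond into the aryl–Rh species and protonate the resulting oxa-π-allyl, the catalyst alone fixing C2 (the ligand enantiomer that delivers the aryl group to the face giving 2S is selected on a model chromone, the side-chain centre being too remote to interfere).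

Step 14
Reactants: 25 (2S)-2-[2,4-bis(tert-butyldimethylsilyloxy)phenyl]-8-[(2R)-5-methyl-2-(prop-1-en-2-yl)-5-(triethylsilyloxy)hexyl]-5,7-bis(triisopropylsilyloxy)chroman-4-one
Product: 26 norkurarinol
Conditions: HF·pyridine (excess), pyridine, THF, 0 °C to rt
Reagents that add atoms: none
Why: Fluoride-driven Si–O cleavage under pyridine-buffered, non-basic conditions should remove all five silyl groups without forming phenoxides, so the retro-oxa-Michael pathway that would scramble C2 stays closed and the tertiary alcohol and isopropenyl group are left alone.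

Compound list
1 | (4R)-limonene 1,2-oxide (cis/trans mixture at the epoxide) | CC12OC1C[C@@H](CC2)C(C)=C | starting material
2 | (3R)-6-oxo-3-(prop-1-en-2-yl)heptanal | C=C(C)[C@H](CCC(C)=O)CC=O | intermediate
3 | (5R)-8,8-dibromo-5-(prop-1-en-2-yl)oct-7-en-2-one | C=C(C)[C@H](CCC(C)=O)CC=C(Br)Br | intermediate
4 | (5R)-8,8-dibromo-2-methyl-5-(prop-1-en-2-yl)oct-7-en-2-ol | C=C(C)[C@H](CCC(C)(C)O)CC=C(Br)Br | intermediate
5 | {[(5R)-8,8-dibromo-2-methyl-5-(prop-1-en-2-yl)oct-7-en-2-yl]oxy}triethylsilane | C=C(C)[C@H](CCC(C)(C)O[Si](CC)(CC)CC)CC=C(Br)Br | intermediate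
6 | lithium (4R)-7-methyl-4-(prop-1-en-2-yl)-7-(triethylsilyloxy)oct-1-yn-1-ide (lithium acetylide) | C=C(C)[C@H](CCC(C)(C)O[Si](CC)(CC)CC)CC#C[Li] | intermediate
7 | lithium (4R)-7-methyl-4-(prop-1-en-2-yl)-7-(triethylsilyloxy)oct-1-yn-1-olate (lithium ynolate) | C=C(C)[C@H](CCC(C)(C)O[Si](CC)(CC)CC)CC#CO[Li] | intermediate
8 | triisopropyl{[(4R)-7-methyl-4-(prop-1-en-2-yl)-7-(triethylsilyloxy)oct-1-yn-1-yl]oxy}silane | C=C(C)[C@H](CCC(C)(C)O[Si](CC)(CC)CC)CC#CO[Si](C(C)C)(C(C)C)C(C)C | intermediate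
9 | 3-ethoxycyclobut-2-en-1-one | CCOC1=CC(=O)C1 | starting material
10 | cyclobutane-1,3-dione | O=C1CC(=O)C1 | intermediate
11 | 3-(triisopropylsilyloxy)cyclobut-2-en-1-one | CC(C)[Si](OC1=CC(=O)C1)(C(C)C)C(C)C | intermediate
12 | 3-(triisopropylsilyloxy)buta-1,3-dien-1-one (vinylketene) | C=C(O[Si](C(C)C)(C(C)C)C(C)C)C=C=O | intermediate
13 | 2-[(2R)-5-methyl-2-(prop-1-en-2-yl)-5-(triethylsilyloxy)hexyl]-3-(triisopropylsilyloxy)-4-[1-(triisopropylsilyloxy)ethenyl]cyclobut-2-en-1-one | C=C(C)[C@H](CCC(C)(C)O[Si](CC)(CC)CC)CC1=C(O[Si](C(C)C)(C(C)C)C(C)C)C(C(=C)O[Si](C(C)C)(C(C)C)C(C)C)C1=O | intermediate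
14 | 2-[(2R)-5-methyl-2-(prop-1-en-2-yl)-5-(triethylsilyloxy)hexyl]-3,5-bis(triisopropylsilyloxy)hexa-1,3,5-trien-1-one (dienylketene) | C=C(C)[C@H](CCC(C)(C)O[Si](CC)(CC)CC)CC(=C=O)C(O[Si](C(C)C)(C(C)C)C(C)C)=CC(=C)O[Si](C(C)C)(C(C)C)C(C)C | intermediate
15 | 2-[(2R)-5-methyl-2-(prop-1-en-2-yl)-5-(triethylsilyloxy)hexyl]-3,5-bis(triisopropylsilyloxy)cyclohexa-2,4-dien-1-one | C=C(C)[C@H](CCC(C)(C)O[Si](CC)(CC)CC)CC1=C(O[Si](C(C)C)(C(C)C)C(C)C)C=C(O[Si](C(C)C)(C(C)C)C(C)C)CC1=O | intermediate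
16 | 2-[(2R)-5-methyl-2-(prop-1-en-2-yl)-5-(triethylsilyloxy)hexyl]-3,5-bis(triisopropylsilyloxy)phenol | C=C(C)[C@H](CCC(C)(C)O[Si](CC)(CC)CC)Cc1c(O)cc(O[Si](C(C)C)(C(C)C)C(C)C)cc1O[Si](C(C)C)(C(C)C)C(C)C | intermediate
17 | 2-hydroxy-3-[(2R)-5-methyl-2-(prop-1-en-2-yl)-5-(triethylsilyloxy)hexyl]-4,6-bis(triisopropylsilyloxy)benzaldehyde | C=C(C)[C@H](CCC(C)(C)O[Si](CC)(CC)CC)Cc1c(O)c(C=O)c(O[Si](C(C)C)(C(C)C)C(C)C)cc1O[Si](C(C)C)(C(C)C)C(C)C | intermediate
18 | 1-{2-hydroxy-3-[(2R)-5-methyl-2-(prop-1-en-2-yl)-5-(triethylsilyloxy)hexyl]-4,6-bis(triisopropylsilyloxy)phenyl}prop-2-yn-1-ol | C=C(C)[C@H](CCC(C)(C)O[Si](CC)(CC)CC)Cc1c(O)c(C(O)C#C)c(O[Si](C(C)C)(C(C)C)C(C)C)cc1O[Si](C(C)C)(C(C)C)C(C)C | intermediate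
19 | 1-{2-hydroxy-3-[(2R)-5-methyl-2-(prop-1-en-2-yl)-5-(triethylsilyloxy)hexyl]-4,6-bis(triisopropylsilyloxy)phenyl}prop-2-yn-1-one (ynone) | C=C(C)[C@H](CCC(C)(C)O[Si](CC)(CC)CC)Cc1c(O)c(C(=O)C#C)c(O[Si](C(C)C)(C(C)C)C(C)C)cc1O[Si](C(C)C)(C(C)C)C(C)C | intermediate
20 | (E)-3-(diethylamino)-1-{2-hydroxy-3-[(2R)-5-methyl-2-(prop-1-en-2-yl)-5-(triethylsilyloxy)hexyl]-4,6-bis(triisopropylsilyloxy)phenyl}prop-2-en-1-one (enaminone) | C=C(C)[C@H](CCC(C)(C)O[Si](CC)(CC)CC)Cc1c(O)c(C(=O)/C=C/N(CC)CC)c(O[Si](C(C)C)(C(C)C)C(C)C)cc1O[Si](C(C)C)(C(C)C)C(C)C | intermediate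
21 | 8-[(2R)-5-methyl-2-(prop-1-en-2-yl)-5-(triethylsilyloxy)hexyl]-5,7-bis(triisopropylsilyloxy)-4H-chromen-4-one | C=C(C)[C@H](CCC(C)(C)O[Si](CC)(CC)CC)Cc1c(O[Si](C(C)C)(C(C)C)C(C)C)cc(O[Si](C(C)C)(C(C)C)C(C)C)c2c1occc2=O | intermediate
22 | 4-bromobenzene-1,3-diol | Oc1ccc(Br)c(O)c1 | starting material
23 | 1-bromo-2,4-bis(tert-butyldimethylsilyloxy)benzene | CC(C)(C)[Si](C)(C)Oc1ccc(Br)c(O[Si](C)(C)C(C)(C)C)c1 | intermediate
24 | [2,4-bis(tert-butyldimethylsilyloxy)phenyl]boronic acid | CC(C)(C)[Si](C)(C)Oc1ccc(B(O)O)c(O[Si](C)(C)C(C)(C)C)c1 | intermediate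
25 | (2S)-2-[2,4-bis(tert-butyldimethylsilyloxy)phenyl]-8-[(2R)-5-methyl-2-(prop-1-en-2-yl)-5-(triethylsilyloxy)hexyl]-5,7-bis(triisopropylsilyloxy)chroman-4-one | C=C(C)[C@H](CCC(C)(C)O[Si](CC)(CC)CC)Cc1c(O[Si](C(C)C)(C(C)C)C(C)C)cc(O[Si](C(C)C)(C(C)C)C(C)C)c2c1O[C@H](c1ccc(O[Si](C)(C)C(C)(C)C)cc1O[Si](C)(C)C(C)(C)C)CC2=O | intermediate
26 | norkurarinol, (2S)-2-(2,4-dihydroxyphenyl)-5,7-dihydroxy-8-[(2R)-5-hydroxy-5-methyl-2-(prop-1-en-2-yl)hexyl]chroman-4-one | C=C(C)[C@H](CCC(C)(C)O)Cc1c(O)cc(O)c2c1O[C@H](c1ccc(O)cc1O)CC2=O | target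

Total step count: 14. Longest linear sequence: 11 (steps 1–5, 7–10, 13, 14).

Steps most likely to fail

Step 7. The vinylketene may be consumed by dimerization or by acylating the phenol product before it meets the alkyne, or the siloxyalkyne may isomerize to a silylketene at the temperature the first ring opening needs. The fallback sets out from 8 and makes the same ketene 12 below room temperature by 1,4-dehydrochlorination instead of electrocyclic opening. Lithium acetoacetate is bis-silylated (TIPSOTf, Et3N) to triisopropylsilyl 3-(triisopropylsilyloxy)but-2-enoate F1, and oxalyl chloride (CH2Cl2, no DMF) converts the silyl ester into 3-(triisopropylsilyloxy)but-2-enoyl chloride F2. Slow addition of Et3N to F2 in the presence of 8 at 0–25 °C should give 12 and its [2+2] adduct 13, and brief warming to 80 °C then needs only the second ring opening and the electrocyclization to come back to the route at 16.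

Step 13. Transmetalation and insertion of the ortho-silyloxy aryl group may be slow, with protodeboronation of 24 competing. Facial selectivity may also erode, or the base may trigger retro-oxa-Michael opening. The fallback sets out from 17 and closes the C2–O1 bond instead of the C2–aryl bond. MeMgBr addition gives 1-{2-hydroxy-3-[(2R)-5-methyl-2-(prop-1-en-2-yl)-5-(triethylsilyloxy)hexyl]-4,6-bis(triisopropylsilyloxy)phenyl}ethan-1-ol F3, and MnO2 oxidation gives the corresponding 2-hydroxyacetophenone F4. Kabbe-type pyrrolidine-mediated condensation (EtOH, 50 °C) of F4 with 2,4-bis(tert-butyldimethylsilyloxy)benzaldehyde F5 (from 2,4-dihydroxybenzaldehyde, TBSCl, imidazole) should pass through 2'-hydroxychalcone F6 and close by oxa-Michael addition to 25 and its C2 epimer F7. These are diastereomers because of the fixed side-chain centre and would be separated by preparative HPLC on a chiral phase. F7 would be re-equilibrated through F6 with the same amine and recycled; the fallback comes back to the route at 25.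

Step 5. Oxygen transfer to the acetylide may be incomplete, and the ynolate may silylate on carbon instead of oxygen. The fallback sets out from 2 and reaches the ynolate by rearrangement of an ester homologue instead of oxidation of an acetylide. Pinnick oxidation gives (3R)-6-oxo-3-(prop-1-en-2-yl)heptanoic acid F8, and TMSCHN2 gives its methyl ester F9. Ketone-selective MeMgBr addition at −78 °C gives methyl (3R)-6-hydroxy-6-methyl-3-(prop-1-en-2-yl)heptanoate F10, and TESOTf/2,6-lutidine gives its triethylsilyl ether F11. Kowalski ester homologation of F11 (CH2Br2/LiTMP, −78 °C; LiHMDS; s-BuLi, warm) should give ynolate 7, and TIPSCl then returns to the route at 8.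

Further compounds
F1 | step 7 | triisopropylsilyl 3-(triisopropylsilyloxy)but-2-enoate | CC(=CC(=O)O[Si](C(C)C)(C(C)C)C(C)C)O[Si](C(C)C)(C(C)C)C(C)C
F2 | step 7 | 3-(triisopropylsilyloxy)but-2-enoyl chloride | CC(=CC(=O)Cl)O[Si](C(C)C)(C(C)C)C(C)C
F3 | step 13 | 1-{2-hydroxy-3-[(2R)-5-methyl-2-(prop-1-en-2-yl)-5-(triethylsilyloxy)hexyl]-4,6-bis(triisopropylsilyloxy)phenyl}ethan-1-ol | C=C(C)[C@H](CCC(C)(C)O[Si](CC)(CC)CC)Cc1c(O)c(C(C)O)c(O[Si](C(C)C)(C(C)C)C(C)C)cc1O[Si](C(C)C)(C(C)C)C(C)C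
F4 | step 13 | 1-{2-hydroxy-3-[(2R)-5-methyl-2-(prop-1-en-2-yl)-5-(triethylsilyloxy)hexyl]-4,6-bis(triisopropylsilyloxy)phenyl}ethan-1-one | C=C(C)[C@H](CCC(C)(C)O[Si](CC)(CC)CC)Cc1c(O)c(C(C)=O)c(O[Si](C(C)C)(C(C)C)C(C)C)cc1O[Si](C(C)C)(C(C)C)C(C)C
F5 | step 13 | 2,4-bis(tert-butyldimethylsilyloxy)benzaldehyde | CC(C)(C)[Si](C)(C)Oc1ccc(C=O)c(O[Si](C)(C)C(C)(C)C)c1
F6 | step 13 | (E)-3-[2,4-bis(tert-butyldimethylsilyloxy)phenyl]-1-{2-hydroxy-3-[(2R)-5-methyl-2-(prop-1-en-2-yl)-5-(triethylsilyloxy)hexyl]-4,6-bis(triisopropylsilyloxy)phenyl}prop-2-en-1-one | C=C(C)[C@H](CCC(C)(C)O[Si](CC)(CC)CC)Cc1c(O)c(C(=O)/C=C/c2ccc(O[Si](C)(C)C(C)(C)C)cc2O[Si](C)(C)C(C)(C)C)c(O[Si](C(C)C)(C(C)C)C(C)C)cc1O[Si](C(C)C)(C(C)C)C(C)C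
F7 | step 13 | (2R)-2-[2,4-bis(tert-butyldimethylsilyloxy)phenyl]-8-[(2R)-5-methyl-2-(prop-1-en-2-yl)-5-(triethylsilyloxy)hexyl]-5,7-bis(triisopropylsilyloxy)chroman-4-one | C=C(C)[C@H](CCC(C)(C)O[Si](CC)(CC)CC)Cc1c(O[Si](C(C)C)(C(C)C)C(C)C)cc(O[Si](C(C)C)(C(C)C)C(C)C)c2c1O[C@@H](c1ccc(O[Si](C)(C)C(C)(C)C)cc1O[Si](C)(C)C(C)(C)C)CC2=O
F8 | step 5 | (3R)-6-oxo-3-(prop-1-en-2-yl)heptanoic acid | C=C(C)[C@H](CCC(C)=O)CC(=O)O
F9 | step 5 | methyl (3R)-6-oxo-3-(prop-1-en-2-yl)heptanoate | C=C(C)[C@H](CCC(C)=O)CC(=O)OC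
F10 | step 5 | methyl (3R)-6-hydroxy-6-methyl-3-(prop-1-en-2-yl)heptanoate | C=C(C)[C@H](CCC(C)(C)O)CC(=O)OC
F11 | step 5 | methyl (3R)-6-methyl-3-(prop-1-en-2-yl)-6-(triethylsilyloxy)heptanoate | C=C(C)[C@H](CCC(C)(C)O[Si](CC)(CC)CC)CC(=O)OC
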